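**Retrosynthetic overview**

- The target is an ester of natural (5aS,6R,9S,9aS)-hydroheptelidic acid (acyl half) with the primary alcohol of its mirror image (alcohol half). Two enantiomeric series are therefore built from one achiral dienyl unit and the two antipodes of a menthyloxybutenolide.
- The last oxepinone and the inter-unit ester are made together: the natural seco acid (ring CO2⁻ next to ring CHO) undergoes carboxylate oxa-Michael addition and intramolecular Horner–Wadsworth–Emmons (HWE) closure on a 2-phosphonoacrylate ester already attached to the CH2OH of the alcohol half.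
- The alcohol half is closed the same way from the mirror-image seco acid with allyl 2-phosphonoacrylate, then acylated at its primary OH with 2-phosphonoacrylic acid.
- Both seco acids come from saponification and C-5a epimerisation of a hydrogenated butenolide-acetal/spiro-carbonate cycloadduct.
- Key step: Au(I) cycloisomerisation of an enynyl tert-butyl carbonate to a (Z)-alkylidene cyclic carbonate diene and, in the same flask, endo Diels–Alder reaction with the butenolide. The gold stage is run once on all of the carbonate and half of the diene solution is diverted to the second butenolide. Ring order: dioxolanone + cyclohexene (alcohol-half series), cyclohexene of the acyl-half series, oxepinone of the alcohol half, oxepinone of the acyl half.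

Assumption: the SMILES is read literally (acyl half natural, alcohol half its mirror image), and both antipodes of 5-menthyloxy-2(5H)-furanone are taken as catalogue items (each is otherwise one step from 5-hydroxy-2(5H)-furanone and d- or l-menthol).

Locants C-5a, C-6, C-9, C-9a below are those of the final 2-benzoxepine units.

**Route**

Step 1
Reactants: 1 (E)-4-methylpent-2-enal
Product: 2 (E)-1,1-dibromo-5-methylhexa-1,3-diene
Conditions: CBr4, PPh3, Zn, CH2Cl2, 0 °C → rt
Reagents that add atoms: carbon tetrabromide, BrC(Br)(Br)Br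
Why: Corey–Fuchs (Ramirez) dibromo-olefination of the aldehyde with Ph3P=CBr2; the existing E-alkene is untouched and no stereocentre is involved.

Step 2
Reactants: 2 (E)-1,1-dibromo-5-methylhexa-1,3-diene
Product: 5 tert-butyl (E)-6-methylhept-4-en-2-yn-1-yl carbonate, via lithium acetylide 3 (not isolated), via lithium alkoxide 4 (not isolated)
Conditions: n-BuLi (2.1 equiv), THF, −78 → 0 °C; (CH2O)n, 0 °C → rt; Boc2O, −20 °C → rt
Reagents that add atoms: formaldehyde (as paraformaldehyde), C=O; di-tert-butyl dicarbonate, CC(C)(C)OC(=O)OC(=O)OC(C)(C)C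
Why: second stage of the Corey–Fuchs alkyne synthesis (Br/Li exchange, Fritsch–Buttenberg–Wiechell shift, deprotonation), then hydroxymethylation of the acetylide and in-flask O-acylation of the alkoxide by Boc2O.

Step 3
Reactants: 5 tert-butyl (E)-6-methylhept-4-en-2-yn-1-yl carbonate; 6 (5R)-5-(l-menthyloxy)furan-2(5H)-one
Product: 8 ent-series endo cycloadduct (3R,3aR,4R,7R,7aR)-3-(l-menthyloxy)-4-isopropyl-3a,4-dihydro-3H-spiro[2-benzofuran-7,4′-[1,3]dioxolane]-1,2′(7aH)-dione, via diene 7 (not isolated)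
Conditions: Ph3PAuNTf2 (2 mol %), CH2Cl2, rt, on all of 5; the solution of 7 is divided in two and one half is set aside under Ar for step 5; to the other half: 6, solvent switch to PhMe, 110 °C, sealed tube (BHT)
Reagents that add atoms: none
Why: Proposed new method: Au(I) 5-exo-dig cycloisomerisation of the propargylic tert-butyl carbonate (anti oxy-auration, loss of isobutene, protodeauration) gives only the (Z)-alkylidene carbonate, so on the diene the ring oxygen is "inside" and the CH2O "outside"; the thermal Diels–Alder reaction then runs endo, anti to the l-menthyloxy group and with the oxygenated terminus bonding to C-α of the butenolide, which sets the future C-6, C-9 and C-9a of the alcohol half in one operation (C-5a is formed cis and corrected in step 9); closest known reactions are the Au-catalysed formation of 4-alkylidene-1,3-dioxolan-2-ones from propargylic tert-butyl carbonates and the regio- and face-selective cycloadditions of 1-acyloxy- and 1-silyloxybutadienes to 5-menthyloxy-2(5H)-furanone.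

Step 4
Reactants: 8 ent-series cycloadduct
Product: 9 (3R,3aR,4S,7R,7aR)-3-(l-menthyloxy)-4-isopropyl-hexahydro-3H-spiro[2-benzofuran-7,4′-[1,3]dioxolane]-1,2′-dione
Conditions: H2 (1 atm), 5 % Rh/Al2O3, EtOAc, rt
Reagents that add atoms: none
Why: heterogeneous hydrogenation of the only C=C bond over rhodium, which unlike palladium does not cleave the allylic carbonate C–O bond; no stereocentre is created and lactone and acetal are inert.

Step 5
Reactants: 7 (4Z)-4-[(2E)-4-methylpent-2-en-1-ylidene]-1,3-dioxolan-2-one (the half of the solution set aside in step 3, used as such); 10 (5S)-5-(d-menthyloxy)furan-2(5H)-one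
Product: 11 natural-series endo cycloadduct (3S,3aS,4S,7S,7aS)-3-(d-menthyloxy)-4-isopropyl-3a,4-dihydro-3H-spiro[2-benzofuran-7,4′-[1,3]dioxolane]-1,2′(7aH)-dione
Conditions: solvent switch to PhMe, 110 °C, sealed tube (BHT)
Reagents that add atoms: none
Why: Proposed new method: thermal Diels–Alder reaction of the (Z)-alkylidene carbonate diene, mirror image of the cycloaddition in step 3 (endo, anti to the d-menthyloxy group, oxygenated terminus to C-α), setting the future C-6, C-9 and C-9a of the acyl half (C-5a is formed cis and corrected in step 11); closest known reactions are the cycloadditions of 1-acyloxy- and 1-silyloxybutadienes to 5-menthyloxy-2(5H)-furanone.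

Step 6
Reactants: 11 natural-series cycloadduct
Product: 12 (3S,3aS,4R,7S,7aS)-3-(d-menthyloxy)-4-isopropyl-hexahydro-3H-spiro[2-benzofuran-7,4′-[1,3]dioxolane]-1,2′-dione
Conditions: H2 (1 atm), 5 % Rh/Al2O3, EtOAc, rt
Reagents that add atoms: none
Why: hydrogenation of the only C=C bond over rhodium, as in step 4; no stereocentre is created.

Step 7
Reactants: 13 prop-2-en-1-yl (diethoxyphosphoryl)acetate
Product: 15 prop-2-en-1-yl 2-(diethoxyphosphoryl)prop-2-enoate, via allyloxy adduct 14 (not isolated)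
Conditions: (CH2O)n, piperidine (cat.), allyl alcohol, 80 °C; then TsOH (cat.), PhMe, reflux (–allyl alcohol)
Reagents that add atoms: formaldehyde (as paraformaldehyde), C=O
Why: Knoevenagel-type methylenation of a phosphonoacetate (Semmelhack protocol): the first-formed acrylate is trapped by the solvent alcohol and released again by acid-catalysed elimination.

Step 8
Reactants: 15 prop-2-en-1-yl 2-(diethoxyphosphoryl)prop-2-enoate
Product: 16 2-(diethoxyphosphoryl)prop-2-enoic acid
Conditions: Pd(PPh3)4 (2 mol %), PhSiH3, CH2Cl2, 0 °C; aqueous work-up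
Reagents that add atoms: none
Why: Pd(0)-catalysed allyl transfer to phenylsilane (Tsuji–Trost deallylation) frees the acid under neutral conditions, with no nucleophile that could add to the vinylphosphonate.

Step 9
Reactants: 9 hydrogenated ent-series cycloadduct; 15 prop-2-en-1-yl 2-(diethoxyphosphoryl)prop-2-enoate
Product: 18 prop-2-en-1-yl (5aR,6S,9R,9aR)-9-hydroxy-9-(hydroxymethyl)-1-oxo-6-(propan-2-yl)-3,5a,6,7,8,9a-hexahydro-2-benzoxepine-4-carboxylate, via lithium seco carboxylate 17 (not isolated)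
Conditions: LiOH (3.0 equiv), THF–H2O, 0 °C → rt; hexane wash, freeze-dry; then 15, LiCl, DBU (0.2 equiv), MeCN, 0 °C → rt
Reagents that add atoms: lithium hydroxide, [Li+].[OH-]
Why: Proposed new method: hydroxide opens the pseudo-ester (menthol leaves, aldehyde appears) and the cyclic carbonate, base epimerises the now enolisable C-5a to the all-equatorial trans isomer, and the carboxylate adds to the 2-phosphonoacrylate (oxa-Michael) to give a phosphonate carbanion that closes the oxepinone by intramolecular Horner–Wadsworth–Emmons olefination, the ring fixing the alkene geometry; closest known reactions are the phenoxide/alkoxide oxa-Michael–HWE annulations of 2-phosphonoacrylates (2H-chromenes, dihydrofurans) and Schweizer vinylphosphonium annulations.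

Step 10
Reactants: 18 ent-series allyl ester diol; 16 2-(diethoxyphosphoryl)prop-2-enoic acid
Product: 19 prop-2-en-1-yl (5aR,6S,9R,9aR)-9-({[2-(diethoxyphosphoryl)prop-2-enoyl]oxy}methyl)-9-hydroxy-1-oxo-6-(propan-2-yl)-3,5a,6,7,8,9a-hexahydro-2-benzoxepine-4-carboxylate
Conditions: DCC, DMAP (5 mol %), CH2Cl2, 0 °C
Reagents that add atoms: none
Why: Steglich esterification; only the primary hydroxyl is acylated because the tertiary one is too hindered, and no stereocentre is touched.

Step 11
Reactants: 12 hydrogenated natural-series cycloadduct; 19 phosphonoacrylate ester of the alcohol half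
Product: 21 [(5aR,6S,9R,9aR)-9-hydroxy-1-oxo-6-(propan-2-yl)-4-[(prop-2-en-1-yloxy)carbonyl]-3,5a,6,7,8,9a-hexahydro-2-benzoxepin-9-yl]methyl (5aS,6R,9S,9aS)-9-hydroxy-9-(hydroxymethyl)-1-oxo-6-(propan-2-yl)-3,5a,6,7,8,9a-hexahydro-2-benzoxepine-4-carboxylate, via lithium seco carboxylate 20 (not isolated)
Conditions: LiOH (3.0 equiv), THF–H2O, 0 °C → rt; hexane wash, freeze-dry; then 19, LiCl, DBU (0.2 equiv), MeCN–DMF, 0 °C → rt
Reagents that add atoms: lithium hydroxide, [Li+].[OH-]
Why: Proposed new method: the saponification, C-5a epimerisation and carboxylate oxa-Michael/intramolecular HWE sequence of step 9, now on the acrylate carried by the alcohol half, so the acyl-half oxepinone and the inter-unit ester form in one operation without protecting the acyl-half diol, and C-5a of the natural half is set trans by thermodynamic control; closest known reactions as in step 9.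

Step 12
Reactants: 21 dimeric allyl ester
Product: 22 CNP0340505.1
Conditions: Pd(PPh3)4 (5 mol %), PhSiH3, CH2Cl2, 0 °C; pH 4 buffer work-up
Reagents that add atoms: none
Why: Pd(0)/PhSiH3 deallylation (Tsuji–Trost) is neutral and leaves both lactones, the inter-unit ester, the conjugated alkenes and the free diols untouched; no stereocentre is affected.

**Compound list**

1 | (E)-4-methylpent-2-enal | CC(C)/C=C/C=O | starting material
2 | (E)-1,1-dibromo-5-methylhexa-1,3-diene | CC(C)/C=C/C=C(Br)Br | intermediate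
3 | lithium (E)-5-methylhex-3-en-1-yn-1-ide | CC(C)/C=C/C#[C-].[Li+] | intermediate
4 | lithium (E)-6-methylhept-4-en-2-yn-1-olate | CC(C)/C=C/C#CC[O-].[Li+] | intermediate
5 | tert-butyl (E)-6-methylhept-4-en-2-yn-1-yl carbonate | CC(C)/C=C/C#CCOC(=O)OC(C)(C)C | intermediate
6 | (5R)-5-{[(1R,2S,5R)-5-methyl-2-(propan-2-yl)cyclohexyl]oxy}furan-2(5H)-one [(5R)-5-(l-menthyloxy)-2(5H)-furanone] | O=C1C=C[C@H](O[C@@H]2C[C@H](C)CC[C@H]2C(C)C)O1 | starting material
7 | (4Z)-4-[(2E)-4-methylpent-2-en-1-ylidene]-1,3-dioxolan-2-one (ring O cis to the dienyl chain) | CC(C)/C=C/C=C1\OC(=O)OC1 | intermediate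
8 | (3R,3aR,4R,7R,7aR)-3-(l-menthyloxy)-4-(propan-2-yl)-3a,4-dihydro-3H-spiro[2-benzofuran-7,4′-[1,3]dioxolane]-1,2′(7aH)-dione (cis-fused lactone; isopropyl, lactone and carbonate CH2 on one face, carbonate O and menthyloxy on the other) | CC(C)[C@@H]1C=C[C@](O3)(COC3=O)[C@@H]2C(=O)O[C@@H](O[C@@H]4C[C@H](C)CC[C@H]4C(C)C)[C@H]12 | intermediate
9 | (3R,3aR,4S,7R,7aR)-3-(l-menthyloxy)-4-(propan-2-yl)hexahydro-3H-spiro[2-benzofuran-7,4′-[1,3]dioxolane]-1,2′-dione (5,6-dihydro 8) | CC(C)[C@@H]1CC[C@](O3)(COC3=O)[C@@H]2C(=O)O[C@@H](O[C@@H]4C[C@H](C)CC[C@H]4C(C)C)[C@H]12 | intermediate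
10 | (5S)-5-{[(1S,2R,5S)-5-methyl-2-(propan-2-yl)cyclohexyl]oxy}furan-2(5H)-one [(5S)-5-(d-menthyloxy)-2(5H)-furanone] | O=C1C=C[C@@H](O[C@H]2C[C@@H](C)CC[C@@H]2C(C)C)O1 | starting material
11 | (3S,3aS,4S,7S,7aS)-3-(d-menthyloxy)-4-(propan-2-yl)-3a,4-dihydro-3H-spiro[2-benzofuran-7,4′-[1,3]dioxolane]-1,2′(7aH)-dione (mirror image of 8) | CC(C)[C@H]1C=C[C@@](O3)(COC3=O)[C@H]2C(=O)O[C@H](O[C@H]4C[C@@H](C)CC[C@@H]4C(C)C)[C@@H]12 | intermediate
12 | (3S,3aS,4R,7S,7aS)-3-(d-menthyloxy)-4-(propan-2-yl)hexahydro-3H-spiro[2-benzofuran-7,4′-[1,3]dioxolane]-1,2′-dione (mirror image of 9) | CC(C)[C@H]1CC[C@@](O3)(COC3=O)[C@H]2C(=O)O[C@H](O[C@H]4C[C@@H](C)CC[C@@H]4C(C)C)[C@@H]12 | intermediate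
13 | prop-2-en-1-yl (diethoxyphosphoryl)acetate | C=CCOC(=O)CP(=O)(OCC)OCC | starting material
14 | prop-2-en-1-yl 2-(diethoxyphosphoryl)-3-(prop-2-en-1-yloxy)propanoate | C=CCOCC(C(=O)OCC=C)P(=O)(OCC)OCC | intermediate
15 | prop-2-en-1-yl 2-(diethoxyphosphoryl)prop-2-enoate | C=CCOC(=O)C(=C)P(=O)(OCC)OCC | intermediate
16 | 2-(diethoxyphosphoryl)prop-2-enoic acid | OC(=O)C(=C)P(=O)(OCC)OCC | intermediate
17 | lithium (1R,2S,3S,6R)-2-formyl-6-hydroxy-6-(hydroxymethyl)-3-(propan-2-yl)cyclohexane-1-carboxylate (CHO, CO2⁻ and isopropyl all trans; OH trans to CO2⁻) | CC(C)[C@@H]1CC[C@](O)(CO)[C@H](C(=O)[O-])[C@H]1C=O.[Li+] | intermediate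
18 | prop-2-en-1-yl (5aR,6S,9R,9aR)-9-hydroxy-9-(hydroxymethyl)-1-oxo-6-(propan-2-yl)-3,5a,6,7,8,9a-hexahydro-2-benzoxepine-4-carboxylate | CC(C)[C@@H]1CC[C@](O)(CO)[C@@H]2C(=O)OCC(C(=O)OCC=C)=C[C@@H]12 | intermediate
19 | prop-2-en-1-yl (5aR,6S,9R,9aR)-9-({[2-(diethoxyphosphoryl)prop-2-enoyl]oxy}methyl)-9-hydroxy-1-oxo-6-(propan-2-yl)-3,5a,6,7,8,9a-hexahydro-2-benzoxepine-4-carboxylate | CC(C)[C@@H]1CC[C@](O)(COC(=O)C(=C)P(=O)(OCC)OCC)[C@@H]2C(=O)OCC(C(=O)OCC=C)=C[C@@H]12 | intermediate
20 | lithium (1S,2R,3R,6S)-2-formyl-6-hydroxy-6-(hydroxymethyl)-3-(propan-2-yl)cyclohexane-1-carboxylate (mirror image of 17) | CC(C)[C@H]1CC[C@@](O)(CO)[C@@H](C(=O)[O-])[C@@H]1C=O.[Li+] | intermediate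
21 | [(5aR,6S,9R,9aR)-9-hydroxy-1-oxo-6-(propan-2-yl)-4-[(prop-2-en-1-yloxy)carbonyl]-3,5a,6,7,8,9a-hexahydro-2-benzoxepin-9-yl]methyl (5aS,6R,9S,9aS)-9-hydroxy-9-(hydroxymethyl)-1-oxo-6-(propan-2-yl)-3,5a,6,7,8,9a-hexahydro-2-benzoxepine-4-carboxylate | CC(C)[C@H]1CC[C@@](O)(CO)[C@H]2C(=O)OCC(C(=O)OC[C@@]3(O)CC[C@@H](C(C)C)[C@@H]4C=C(C(=O)OCC=C)COC(=O)[C@H]43)=C[C@H]12 | intermediate
22 | CNP0340505.1: [(5aR,6S,9R,9aR)-4-carboxy-9-hydroxy-1-oxo-6-(propan-2-yl)-3,5a,6,7,8,9a-hexahydro-2-benzoxepin-9-yl]methyl (5aS,6R,9S,9aS)-9-hydroxy-9-(hydroxymethyl)-1-oxo-6-(propan-2-yl)-3,5a,6,7,8,9a-hexahydro-2-benzoxepine-4-carboxylate | CC(C)[C@H]1CC[C@@](O)(CO)[C@H]2C(=O)OCC(C(=O)OC[C@@]3(O)CC[C@@H](C(C)C)[C@@H]4C=C(C(=O)O)COC(=O)[C@H]43)=C[C@H]12 | target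

**Step count and risks**

Total step count: 12. Longest linear sequence: 8 (steps 1, 2, 3, 4, 9, 10, 11, 12).

The three steps most likely to fail:

Steps 3 and 5 (the same cycloaddition in the two series; step 3 also carries the gold stage). The diene is 1,1,4-trisubstituted with an inside oxygen and may add too slowly to the butenolide at temperatures the acetal tolerates. The fallback for step 3 sets out from 5 and 6 and comes back at 8. The gold step is run alone and 7 is isolated by filtration through silica. Butenolide 6 is brominated (Br2, then Et3N) to (5R)-3-bromo-5-(l-menthyloxy)furan-2(5H)-one F1, a more electron-poor dienophile. Its cycloaddition with 7 (PhMe, 80 °C) gives the 7a-bromo derivative of 8 F2. Bu3SnH/AIBN then replaces bromine by hydrogen at the ring-fusion carbon, where the cis-fused lactone is strongly preferred, to give 8. For step 5 the same detour sets out from 7 and 10, passes through (5S)-3-bromo-5-(d-menthyloxy)furan-2(5H)-one F3 and the 7a-bromo derivative of 11 F4, and comes back at 11.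

Step 9. A carboxylate is a weak Michael donor, the aldehyde enolate can compete, and the product diol can translactonise under base. The fallback sets out from 9 and comes back at 18. LiOH followed by acidification gives the ent-series lactone aldehyde 3a-hydroxy-1-oxo-6-(propan-2-yl)octahydro-2-benzofuran-7-carbaldehyde F5, in which the γ-lactone closes on the CH2OH and C-5a is already epimerised. A Morita–Baylis–Hillman reaction with allyl acrylate (DABCO) gives the allylic alcohol F6 as both carbinol epimers. CBr4/PPh3 (SN2′) gives the (Z)-2-(bromomethyl)enoate F7. One equivalent of LiOH at 0 °C opens the γ-lactone to the lithium carboxylate F8, which is not isolated and closes the oxepinone by intramolecular O-alkylation to give 18.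

Step 11. This is the same annulation, but its first bond is intermolecular between two advanced fragments. The fallback sets out from 12 and 18 and comes back at 21. Compound 12 is taken through the step 9 conditions with 15 to the natural-series allyl ester F9. Pd(PPh3)4/PhSiH3 gives natural hydroheptelidic acid F10. Compound 18 is tosylated at the primary hydroxyl (TsCl, pyridine) to the tosylate F11 and closed with K2CO3 in MeCN to the spiro-epoxide allyl ent-heptelidate F12. The caesium salt of F10 then opens the epoxide at its CH2 terminus (DMF, 60 °C), leaving the tertiary C–O bond and its configuration intact, to give 21.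

Further compounds
F1 | step 3 | (5R)-3-bromo-5-{[(1R,2S,5R)-5-methyl-2-(propan-2-yl)cyclohexyl]oxy}furan-2(5H)-one | O=C1C(Br)=C[C@H](O[C@@H]2C[C@H](C)CC[C@H]2C(C)C)O1
F2 | step 3 | 7a-bromo derivative of 8 (Br in place of H at the lactone ring-fusion carbon next to C=O) | CC(C)[C@@H]1C=C[C@](O3)(COC3=O)[C@]2(Br)C(=O)O[C@@H](O[C@@H]4C[C@H](C)CC[C@H]4C(C)C)[C@H]12
F3 | step 5 | (5S)-3-bromo-5-{[(1S,2R,5S)-5-methyl-2-(propan-2-yl)cyclohexyl]oxy}furan-2(5H)-one | O=C1C(Br)=C[C@@H](O[C@H]2C[C@@H](C)CC[C@@H]2C(C)C)O1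
F4 | step 5 | 7a-bromo derivative of 11 (mirror image of F2) | CC(C)[C@H]1C=C[C@@](O3)(COC3=O)[C@@]2(Br)C(=O)O[C@H](O[C@H]4C[C@@H](C)CC[C@@H]4C(C)C)[C@@H]12
F5 | step 9 | ent-series 3a-hydroxy-1-oxo-6-(propan-2-yl)octahydro-2-benzofuran-7-carbaldehyde (cis-fused γ-lactone, CHO trans to both neighbours) | CC(C)[C@@H]1CC[C@]2(O)COC(=O)[C@@H]2[C@H]1C=O
F6 | step 9 | prop-2-en-1-yl 2-{hydroxy[3a-hydroxy-1-oxo-6-(propan-2-yl)octahydro-2-benzofuran-7-yl]methyl}prop-2-enoate (both carbinol epimers) | CC(C)[C@@H]1CC[C@]2(O)COC(=O)[C@@H]2[C@H]1C(O)C(=C)C(=O)OCC=C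
F7 | step 9 | prop-2-en-1-yl (2Z)-2-(bromomethyl)-3-[3a-hydroxy-1-oxo-6-(propan-2-yl)octahydro-2-benzofuran-7-yl]prop-2-enoate | CC(C)[C@@H]1CC[C@]2(O)COC(=O)[C@@H]2[C@H]1/C=C(\CBr)C(=O)OCC=C
F8 | step 9 | lithium 2-{(1Z)-3-bromo-2-[(prop-2-en-1-yloxy)carbonyl]prop-1-en-1-yl}-6-hydroxy-6-(hydroxymethyl)-3-(propan-2-yl)cyclohexane-1-carboxylate (ent series) | CC(C)[C@@H]1CC[C@](O)(CO)[C@H](C(=O)[O-])[C@H]1/C=C(\CBr)C(=O)OCC=C.[Li+]
F9 | step 11 | prop-2-en-1-yl (5aS,6R,9S,9aS)-9-hydroxy-9-(hydroxymethyl)-1-oxo-6-(propan-2-yl)-3,5a,6,7,8,9a-hexahydro-2-benzoxepine-4-carboxylate | CC(C)[C@H]1CC[C@@](O)(CO)[C@H]2C(=O)OCC(C(=O)OCC=C)=C[C@H]12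
F10 | step 11 | (5aS,6R,9S,9aS)-9-hydroxy-9-(hydroxymethyl)-1-oxo-6-(propan-2-yl)-3,5a,6,7,8,9a-hexahydro-2-benzoxepine-4-carboxylic acid (natural hydroheptelidic acid) | CC(C)[C@H]1CC[C@@](O)(CO)[C@H]2C(=O)OCC(C(=O)O)=C[C@H]12
F11 | step 11 | prop-2-en-1-yl (5aR,6S,9R,9aR)-9-hydroxy-9-{[(4-methylbenzenesulfonyl)oxy]methyl}-1-oxo-6-(propan-2-yl)-3,5a,6,7,8,9a-hexahydro-2-benzoxepine-4-carboxylate | CC(C)[C@@H]1CC[C@](O)(COS(=O)(=O)c3ccc(C)cc3)[C@@H]2C(=O)OCC(C(=O)OCC=C)=C[C@@H]12
F12 | step 11 | prop-2-en-1-yl ent-heptelidate (spiro-epoxide from the 9-OH and 9-CH2 of 18) | CC(C)[C@@H]1CC[C@]3(CO3)[C@@H]2C(=O)OCC(C(=O)OCC=C)=C[C@@H]12
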